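**Plan**

1. The chain is numbered from the ketone carbon (C1) through the carbinol (C2) to C14, and this numbering is used for all intermediates. The retrosynthesis cuts aryl–C1 (aryllithium + Weinreb amide), then C6–C7 (key step), then C4–C5 (isopropenyl Grignard on a malic-acid aldehyde).
2. Enabling feature: C6–C7 is the central σ-bond of the 1,5-diene C4=C5(Me)–C6–C7–C8=C9, and C4 is γ to the C1 carboxyl. Closing C1(=O)–O–C4 gives a five-membered γ-lactone (ring atoms O, C1, C2, C3, C4) that carries C5/C6 as an isopropenyl group, i.e. an allylic carboxylate set up for SN2′ attack at C6.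
3. Key event: Pd(0) opens this temporary lactone to a 2-methyl-π-allyl carboxylate, and the geranyl unit enters at C6 as its sulfonyl-stabilised C7 carbanion. One step forms C6–C7, the (4E)-alkene and the free C1 acid, from both C4 epimers of the lactone.
4. Forward order: (R)-malic acid → dioxolanone → aldehyde → isopropenyl lactone (C1–C6); union with geranyl phenyl sulfone (C7–C14); desulfonylation; Weinreb amide; aryl ketone; global deprotection. The only rings made are the temporary dioxolanone and lactone.
5. Stereochemistry: C2 (R) comes from (R)-malic acid and is never a reacting centre; 8E comes from geranyl bromide; 4E is set in the key step by the syn-π-allyl.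
6. Helpers removed later: the lactone (opened in the key step), PhSO2 (step 8), TBS and MOM (step 12).

Key step: step 7

**Step 1**
Reactants: 1 (R)-malic acid
Product: 2 (R)-2-(2,2-dimethyl-5-oxo-1,3-dioxolan-4-yl)acetic acid
Conditions: Me2C(OMe)2, PPTS (cat.), rt
Reagents that add atoms: 2,2-dimethoxypropane, COC(C)(C)OC
Why: Acid-catalysed acetal exchange should tie the α-hydroxy acid of (R)-malic acid into the five-membered 1,3-dioxolan-4-one (favoured over the six-membered alternative through the β-carboxyl), which masks C1 and C2–OH, leaves the C4 carboxyl free and does not touch the stereocentre.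

**Step 2**
Reactants: 2 (R)-2-(2,2-dimethyl-5-oxo-1,3-dioxolan-4-yl)acetic acid
Product: 3 (R)-5-(2-hydroxyethyl)-2,2-dimethyl-1,3-dioxolan-4-one
Conditions: BH3·SMe2, THF, 0 °C → rt; neutral aqueous work-up
Reagents that add atoms: none
Why: Borane reduces a free carboxylic acid much faster than the ester-type dioxolanone carbonyl (chemoselective borane reduction), so only C4 should be reduced.

**Step 3**
Reactants: 3 (R)-5-(2-hydroxyethyl)-2,2-dimethyl-1,3-dioxolan-4-one
Product: 4 (R)-2-(2,2-dimethyl-5-oxo-1,3-dioxolan-4-yl)acetaldehyde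
Conditions: Dess–Martin periodinane, NaHCO3, CH2Cl2, 0 °C → rt
Reagents that add atoms: none
Why: Dess–Martin oxidation runs under buffered, near-neutral conditions, which should spare the acid-labile dioxolanone and avoid β-elimination of the C2 oxygen from the aldehyde.

**Step 4**
Reactants: 4 (R)-2-(2,2-dimethyl-5-oxo-1,3-dioxolan-4-yl)acetaldehyde; 5 isopropenylmagnesium bromide
Product: 7 (3R)-3-hydroxy-5-(prop-1-en-2-yl)oxolan-2-one (mixture of C5 epimers), via hydroxy-dioxolanone adduct 6 (not isolated)
Conditions: 5 (1.1 equiv), THF, −78 °C; sat. NH4Cl; then PPTS (cat.), CH2Cl2, rt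
Reagents that add atoms: none
Why: At −78 °C the Grignard reagent should add to the aldehyde in preference to the dioxolanone carbonyl, and the resulting C4 alcohol then acylates itself on the activated C1 carbonyl with loss of acetone (lactonisation by acyl transfer) to give the γ-lactone; the new C4 centre forms without control on purpose, as it is destroyed in step 7.

**Step 5**
Reactants: 7 (3R)-3-hydroxy-5-(prop-1-en-2-yl)oxolan-2-one
Product: 8 (3R)-3-[(tert-butyldimethylsilyl)oxy]-5-(prop-1-en-2-yl)oxolan-2-one (mixture of C5 epimers)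
Conditions: TBSCl, imidazole, DMF, rt
Reagents that add atoms: tert-butyldimethylsilyl chloride, CC(C)(C)[Si](C)(C)Cl
Why: Standard imidazole-promoted silylation of the secondary α-hydroxyl, which removes the acidic OH before the carbanion chemistry and shields the lactone carbonyl.

**Step 6**
Reactants: 9 geranyl bromide
Product: 10 geranyl phenyl sulfone, {[(2E)-3,7-dimethylocta-2,6-dien-1-yl]sulfonyl}benzene
Conditions: PhSO2Na, DMF, rt
Reagents that add atoms: sodium benzenesulfinate, [Na+].[O-]S(=O)c1ccccc1
Why: S-Alkylation of the sulfinate by SN2 displacement of the primary allylic bromide should give the sulfone with the 2E double bond unchanged.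

**Step 7**
Reactants: 8 (3R)-3-[(tert-butyldimethylsilyl)oxy]-5-(prop-1-en-2-yl)oxolan-2-one; 10 geranyl phenyl sulfone
Product: 12 (2R,4E,8E)-2-[(tert-butyldimethylsilyl)oxy]-5,9,13-trimethyl-7-(phenylsulfonyl)tetradeca-4,8,12-trienoic acid (C7 epimers), via sodio sulfone carbanion 11 (not isolated)
Conditions: 10 (1.2 equiv), NaHMDS, THF, −78 °C; added slowly to 8, Pd(PPh3)4 (5 mol %), THF, 0 °C → rt; cold 0.5 M HCl
Reagents that add atoms: none
Why: Proposed new method: Pd(0) should ionise the allylic C4–O bond of either C4 epimer of 8 to the same zwitterionic syn-1-alkyl-2-methyl-π-allylpalladium carboxylate, and the soft sulfonyl-stabilised carbanion 11 (conjugate acid pKa about 23) should attack it from outside the metal at the unsubstituted C6 terminus, an overall SN2′ ring opening that forms C6–C7, sets C4=C5 and frees the C1 carboxylate. The closest known reaction types are the Tsuji–Trost alkylation of vinyl lactones and of 1-alkyl-2-methyl-π-allyl complexes with malonate- or sulfonylacetate-type carbanions, the palladium-catalysed allylation of α-sulfonyl carbanions, and the alkylation of allyl sulfone anions with allylic halides; new is the use of a singly stabilised allyl sulfone anion on a lactone-derived π-allyl. No ring is closed: the five-membered lactone (O, C1, C2, C3, C4) is the temporary ring and is opened. The new stereocentre C7 is uncontrolled and is erased in step 8, while the E geometry of C4=C5 is controlled by the syn preference of the C3 chain on the π-allyl (an anti chain would clash with the C6 methylene), which both epimers reach by η3–η1–η3 equilibration, hence the stereoconvergence. The step needs α-attack of the carbanion (the sulfone localises charge at C7 and γ-attack would build a quaternary centre), attack at C6 rather than C4 (less hindered terminus, remote from the carboxylate) and allylation faster than acylation of the lactone carbonyl or removal of the C2–H, which slow addition of 11 to the pre-mixed lactone and catalyst, the sodium counter-ion and the flanking OTBS group should secure. C2 lies outside the allyl unit and keeps its configuration.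

**Step 8**
Reactants: 12 (2R,4E,8E)-2-[(tert-butyldimethylsilyl)oxy]-5,9,13-trimethyl-7-(phenylsulfonyl)tetradeca-4,8,12-trienoic acid
Product: 13 (2R,4E,8E)-2-[(tert-butyldimethylsilyl)oxy]-5,9,13-trimethyltetradeca-4,8,12-trienoic acid
Conditions: PdCl2(dppp) (5 mol %), LiBHEt3 (3.5 equiv), THF, 0 °C → rt; 1 M HCl
Reagents that add atoms: none
Why: Palladium-catalysed reductive desulfonylation, in which Pd(0) ionises the allylic C7–S bond and hydride is delivered to the less substituted C7 terminus of the π-allyl, should return the C8=C9 alkene in place with E geometry, the acid being carried as its inert lithium carboxylate.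

**Step 9**
Reactants: 13 (2R,4E,8E)-2-[(tert-butyldimethylsilyl)oxy]-5,9,13-trimethyltetradeca-4,8,12-trienoic acid
Product: 14 (2R,4E,8E)-2-[(tert-butyldimethylsilyl)oxy]-N-methoxy-N,5,9,13-tetramethyltetradeca-4,8,12-trienamide
Conditions: MeNH(OMe)·HCl, EDC·HCl, HOBt, iPr2NEt, CH2Cl2, 0 °C → rt
Reagents that add atoms: N,O-dimethylhydroxylamine hydrochloride, CNOC.Cl
Why: Carbodiimide/HOBt amide coupling gives the Weinreb amide, and an α-silyloxy acid has no azlactone pathway, so C2 should not epimerise.

**Step 10**
Reactants: 15 4-bromoresorcinol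
Product: 16 1-bromo-2,4-bis(methoxymethoxy)benzene
Conditions: MOMCl, iPr2NEt, CH2Cl2, 0 °C → rt
Reagents that add atoms: chloromethyl methyl ether, COCCl
Why: O-Alkylation of both phenols with MOMCl gives acetal ethers that survive the aryllithium of step 11 and stabilise it by chelation.

**Step 11**
Reactants: 16 1-bromo-2,4-bis(methoxymethoxy)benzene; 14 (2R,4E,8E)-2-[(tert-butyldimethylsilyl)oxy]-N-methoxy-N,5,9,13-tetramethyltetradeca-4,8,12-trienamide
Product: 18 (2R,4E,8E)-1-[2,4-bis(methoxymethoxy)phenyl]-2-[(tert-butyldimethylsilyl)oxy]-5,9,13-trimethyltetradeca-4,8,12-trien-1-one, via aryllithium 17 (not isolated)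
Conditions: 16, n-BuLi, THF, −78 °C; then 14, −78 → −40 °C; sat. NH4Cl
Reagents that add atoms: none
Why: Bromine–lithium exchange gives the aryllithium, whose addition to the Weinreb amide stops at the chelated tetrahedral intermediate (Weinreb ketone synthesis), so that neither over-addition nor base-induced epimerisation at C2 should occur.

**Step 12**
Reactants: 18 (2R,4E,8E)-1-[2,4-bis(methoxymethoxy)phenyl]-2-[(tert-butyldimethylsilyl)oxy]-5,9,13-trimethyltetradeca-4,8,12-trien-1-one
Product: 19 (2R,4E,8E)-1-(2,4-dihydroxyphenyl)-2-hydroxy-5,9,13-trimethyltetradeca-4,8,12-trien-1-one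
Conditions: HCl (ca. 1 M in MeOH), 0 °C → rt
Reagents that add atoms: none
Why: Acid-catalysed methanolysis should cleave both aryl MOM acetals and the secondary silyl ether in one operation under conditions mild enough to leave the three trisubstituted alkenes and the α-ketol stereocentre untouched.

**Compound list**

1 | (R)-malic acid | OC(=O)C[C@@H](O)C(=O)O | starting material
2 | (R)-2-(2,2-dimethyl-5-oxo-1,3-dioxolan-4-yl)acetic acid | OC(=O)C[C@H]1OC(C)(C)OC1=O | intermediate
3 | (R)-5-(2-hydroxyethyl)-2,2-dimethyl-1,3-dioxolan-4-one | OCC[C@H]1OC(C)(C)OC1=O | intermediate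
4 | (R)-2-(2,2-dimethyl-5-oxo-1,3-dioxolan-4-yl)acetaldehyde | O=CC[C@H]1OC(C)(C)OC1=O | intermediate
5 | isopropenylmagnesium bromide | C=C(C)[Mg]Br | starting material
6 | (5R)-5-(2-hydroxy-3-methylbut-3-en-1-yl)-2,2-dimethyl-1,3-dioxolan-4-one (both carbinol epimers, not isolated) | C=C(C)C(O)C[C@H]1OC(C)(C)OC1=O | intermediate
7 | (3R)-3-hydroxy-5-(prop-1-en-2-yl)oxolan-2-one (C5 epimers) | C=C(C)C1C[C@@H](O)C(=O)O1 | intermediate
8 | (3R)-3-[(tert-butyldimethylsilyl)oxy]-5-(prop-1-en-2-yl)oxolan-2-one (C5 epimers) | C=C(C)C1C[C@@H](O[Si](C)(C)C(C)(C)C)C(=O)O1 | intermediate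
9 | geranyl bromide, (2E)-1-bromo-3,7-dimethylocta-2,6-diene | CC(C)=CCC/C(C)=C/CBr | starting material
10 | geranyl phenyl sulfone | CC(C)=CCC/C(C)=C/CS(=O)(=O)c1ccccc1 | intermediate
11 | sodium salt of the α-sulfonyl carbanion of 10 (not isolated) | CC(C)=CCC/C(C)=C/[CH-]S(=O)(=O)c1ccccc1.[Na+] | intermediate
12 | (2R,4E,8E)-2-[(tert-butyldimethylsilyl)oxy]-5,9,13-trimethyl-7-(phenylsulfonyl)tetradeca-4,8,12-trienoic acid (C7 epimers) | CC(C)=CCC/C(C)=C/C(C/C(C)=C/C[C@@H](O[Si](C)(C)C(C)(C)C)C(=O)O)S(=O)(=O)c1ccccc1 | intermediate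
13 | (2R,4E,8E)-2-[(tert-butyldimethylsilyl)oxy]-5,9,13-trimethyltetradeca-4,8,12-trienoic acid | CC(C)=CCC/C(C)=C/CC/C(C)=C/C[C@@H](O[Si](C)(C)C(C)(C)C)C(=O)O | intermediate
14 | (2R,4E,8E)-2-[(tert-butyldimethylsilyl)oxy]-N-methoxy-N,5,9,13-tetramethyltetradeca-4,8,12-trienamide | CC(C)=CCC/C(C)=C/CC/C(C)=C/C[C@@H](O[Si](C)(C)C(C)(C)C)C(=O)N(C)OC | intermediate
15 | 4-bromoresorcinol (4-bromobenzene-1,3-diol) | Oc1ccc(Br)c(O)c1 | starting material
16 | 1-bromo-2,4-bis(methoxymethoxy)benzene | COCOc1ccc(Br)c(OCOC)c1 | intermediate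
17 | [2,4-bis(methoxymethoxy)phenyl]lithium (not isolated) | [Li]c1ccc(OCOC)cc1OCOC | intermediate
18 | (2R,4E,8E)-1-[2,4-bis(methoxymethoxy)phenyl]-2-[(tert-butyldimethylsilyl)oxy]-5,9,13-trimethyltetradeca-4,8,12-trien-1-one | CC(C)=CCC/C(C)=C/CC/C(C)=C/C[C@@H](O[Si](C)(C)C(C)(C)C)C(=O)c1ccc(OCOC)cc1OCOC | intermediate
19 | (2R,4E,8E)-1-(2,4-dihydroxyphenyl)-2-hydroxy-5,9,13-trimethyltetradeca-4,8,12-trien-1-one | CC(C)=CCC/C(C)=C/CC/C(C)=C/C[C@@H](O)C(=O)c1ccc(O)cc1O | target

**Step count**

Total steps: 12. Longest linear sequence: 10 (steps 1–5, 7–9, 11, 12).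

**Steps most likely to fail**

Step 7 (Proposed new method). The carbanion may acylate the lactone carbonyl or abstract the C2–H faster than the π-allyl is alkylated, which would consume the lactone or erode the configuration at C2; attack at the wrong allyl terminus or through the anti-π-allyl would lower regio- and E-selectivity. The fallback uses the known palladium alkylation with a doubly stabilised, weakly basic carbanion. It sets out from 10, which is deprotonated twice with LDA in THF at −78 °C and acylated with methyl chloroformate to give methyl (3E)-4,8-dimethyl-2-(phenylsulfonyl)nona-3,7-dienoate F1. Sodium hydride in THF converts it into its sodium salt F2, which is too weak a base and nucleophile to attack the lactone. With 8 and Pd(PPh3)4 in THF (rt to 50 °C), Tsuji–Trost alkylation at the C6 terminus should give (2R,4E,8E)-2-[(tert-butyldimethylsilyl)oxy]-7-(methoxycarbonyl)-5,9,13-trimethyl-7-(phenylsulfonyl)tetradeca-4,8,12-trienoic acid F3. Krapcho demethoxycarbonylation (LiI, DMF, 120 °C) removes the ester and returns to the route at 12.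

Step 4. The Grignard reagent may attack the activated dioxolanone carbonyl, or act as a base and trigger β-elimination of the C2 oxygen from the enolisable aldehyde. The fallback builds the C4–C5 bond by acylation and then reduces. It sets out from 2, which with oxalyl chloride and catalytic DMF in CH2Cl2 gives (R)-2-(2,2-dimethyl-5-oxo-1,3-dioxolan-4-yl)acetyl chloride F4. Stille acylation with tributyl(isopropenyl)stannane (BnPdCl(PPh3)2 cat., THF, 50 °C) gives (R)-2,2-dimethyl-5-(3-methyl-2-oxobut-3-en-1-yl)-1,3-dioxolan-4-one F5. Luche reduction (NaBH4, CeCl3·7H2O, MeOH, −78 °C) gives 6, which lactonises with PPTS and comes back to the route at 7.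

Step 12. Under acid the free C2–OH or methanol may add across a protonated trisubstituted alkene (tetrahydrofuran formation from C2–O onto C5, or polyene cyclisation), and slow enolisation of the ketol may erode the configuration at C2 before the para MOM ether is cleaved. The fallback replaces acid by neutral deprotections. It sets out from 15, which with allyl bromide and K2CO3 in acetone gives 1-bromo-2,4-bis(prop-2-en-1-yloxy)benzene F6. Bromine–lithium exchange (n-BuLi, THF, −78 °C) gives [2,4-bis(prop-2-en-1-yloxy)phenyl]lithium F7, which adds to 14 to give (2R,4E,8E)-1-[2,4-bis(prop-2-en-1-yloxy)phenyl]-2-[(tert-butyldimethylsilyl)oxy]-5,9,13-trimethyltetradeca-4,8,12-trien-1-one F8. Pd(PPh3)4 with morpholine in THF at rt removes both allyl groups to give (2R,4E,8E)-2-[(tert-butyldimethylsilyl)oxy]-1-(2,4-dihydroxyphenyl)-5,9,13-trimethyltetradeca-4,8,12-trien-1-one F9. HF·pyridine in THF/pyridine at 0 °C cleaves the silyl ether and comes back to the route at 19.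

**Further compounds**

F1 | step 7 | methyl (3E)-4,8-dimethyl-2-(phenylsulfonyl)nona-3,7-dienoate | CC(C)=CCC/C(C)=C/C(C(=O)OC)S(=O)(=O)c1ccccc1
F2 | step 7 | sodium salt of F1 | CC(C)=CCC/C(C)=C/[C-](C(=O)OC)S(=O)(=O)c1ccccc1.[Na+]
F3 | step 7 | (2R,4E,8E)-2-[(tert-butyldimethylsilyl)oxy]-7-(methoxycarbonyl)-5,9,13-trimethyl-7-(phenylsulfonyl)tetradeca-4,8,12-trienoic acid | CC(C)=CCC/C(C)=C/C(C/C(C)=C/C[C@@H](O[Si](C)(C)C(C)(C)C)C(=O)O)(C(=O)OC)S(=O)(=O)c1ccccc1
F4 | step 4 | (R)-2-(2,2-dimethyl-5-oxo-1,3-dioxolan-4-yl)acetyl chloride | O=C(Cl)C[C@H]1OC(C)(C)OC1=O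
F5 | step 4 | (R)-2,2-dimethyl-5-(3-methyl-2-oxobut-3-en-1-yl)-1,3-dioxolan-4-one | C=C(C)C(=O)C[C@H]1OC(C)(C)OC1=O
F6 | step 12 | 1-bromo-2,4-bis(prop-2-en-1-yloxy)benzene | C=CCOc1ccc(Br)c(OCC=C)c1
F7 | step 12 | [2,4-bis(prop-2-en-1-yloxy)phenyl]lithium | [Li]c1ccc(OCC=C)cc1OCC=C
F8 | step 12 | (2R,4E,8E)-1-[2,4-bis(prop-2-en-1-yloxy)phenyl]-2-[(tert-butyldimethylsilyl)oxy]-5,9,13-trimethyltetradeca-4,8,12-trien-1-one | CC(C)=CCC/C(C)=C/CC/C(C)=C/C[C@@H](O[Si](C)(C)C(C)(C)C)C(=O)c1ccc(OCC=C)cc1OCC=C
F9 | step 12 | (2R,4E,8E)-2-[(tert-butyldimethylsilyl)oxy]-1-(2,4-dihydroxyphenyl)-5,9,13-trimethyltetradeca-4,8,12-trien-1-one | CC(C)=CCC/C(C)=C/CC/C(C)=C/C[C@@H](O[Si](C)(C)C(C)(C)C)C(=O)c1ccc(O)cc1O
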